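Late in the amber run target fell while over-reaction product rose. Between 1.00 min and 1.50 min over-reaction product rose from 55.4% to 72.7%, while target averaged 14.9%. Dividing the gain per minute by that average, I read a first-order loss of 2.32 min⁻¹, and I kept 0.431 min as the lifetime of target, the mean time a molecule of it lasts before going on. The thing to watch is how many lifetimes the reacted material has aged.

| flask | starting material | partner | second substrate | remark | time |
|---|---|---|---|---|---|
| blue | 0.10 M | 0.11 M | 0.10 M | run made earlier |  |
| red | 0.10 M | 0.15 M | 0.10 M | run made earlier |  |
| amber | 0.10 M | 0.24 M | 0.10 M | run made earlier |  |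
| green | 0.10 M | 0.11 M | 0.20 M | run made earlier |  |
| alder | 0.10 M | 0.110 M | 0.100 M (fed, over 2.50 min) | a stirred flask in which second substrate is dosed at a steady rate over 2.50 min without added volume, worked up at 2.5 min | 2.5 min |
| maple | 0.10 M (fed, over 2.50 min) | 0.110 M | 0.100 M | all but starting material at the start; starting material goes in evenly over 2.50 min, the run ends at 2.5 min | 2.5 min |
| birch | 0.10 M | 0.110 M | 0.100 M | a closed flask charged with all of it at once and left for 2.5 min | 2.5 min |
| oak | 0.10 M | 0.110 M | 0.100 M | a single well-mixed tank run continuously and read at steady state, 2.5 min in it on average |  |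

| run | time / min | target / % | over-reaction product / % | starting material / % |
|---|---|---|---|---|
| blue | 0.417 | 16.8 | 11.3 | 71.6 |
| blue | 0.833 | 14.9 | 26.9 | 57.8 |
| blue | 1.33 | 10.9 | 42.0 | 47.9 |
| blue | 1.50 | 9.8 | 46.2 | 44.2 |
| blue | 2.00 | 6.8 | 55.5 | 37.7 |
| blue | 2.50 | 4.7 | 62.7 | 32.4 |
| red | 0.250 | 19.0 | 7.8 | 73.8 |
| red | 0.417 | 21.2 | 15.2 | 64.0 |
| red | 0.667 | 19.9 | 27.8 | 52.8 |
| red | 1.00 | 15.9 | 41.2 | 43.3 |
| red | 2.00 | 7.4 | 67.2 | 24.9 |
| red | 3.00 | 4.0 | 80.2 | 16.1 |
| amber | 0.200 | 25.7 | 7.7 | 66.4 |
| amber | 0.667 | 25.7 | 38.1 | 35.9 |
| amber | 1.00 | 18.6 | 55.4 | 25.8 |
| amber | 1.50 | 11.2 | 72.7 | 16.4 |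
| amber | 2.50 | 4.0 | 89.4 | 6.7 |
| amber | 3.00 | 3.0 | 92.9 | 4.1 |
| green | 0.667 | 15.7 | 20.5 | 63.0 |
| green | 1.33 | 11.0 | 42.0 | 47.4 |
| green | 2.00 | 6.5 | 54.5 | 37.8 |
| green | 2.50 | 5.4 | 62.5 | 33.5 |
| green | 3.00 | 4.1 | 67.6 | 29.0 |

(readings scatter by 0.3 percentage points)

- the stated concentrations are those of everything mixed, before any reaction; amounts are the same in each set-up
- the feed brings no volume worth counting
- the earlier runs were made in a closed, stirred flask

- the set-up with the highest share of target in all that became target or over-reaction product, at the outlet or at the end ("none" if the first two lie within 2 percentage points) (alder / maple / birch / oak / none)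
- share of target in all that became target or over-reaction product, at the outlet or at the end, alder
- share of target in all that became target or over-reaction product, at the outlet or at the end, maple
- share of target in all that became target or over-reaction product, at the outlet or at the end, birch
- share of target in all that became target or over-reaction product, at the outlet or at the end, oak

I built the flask up around that frozen lifetime, starting with formation of target and its first-order loss. In the steady tank oak, over-reaction product at the outlet equals target times the mean time over the lifetime. That mean time is 5.81 lifetimes, so the share of target in target plus over-reaction product (the selectivity) is 14.7%, with no need for a formation rate.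

Next I added the time course of formation. Birch is the blue recipe, whose reading at 2.50 min gives a share of 6.97%. The share is low there because the lifetime is short against the run.

For maple I took material to react evenly over the run, with ages spread from nothing to the whole time, which gives a share of 17.2%. Starting material builds up from nothing in maple, so I expected formation to lean late and the share to stand above that estimate.

Last came second substrate. At 2.00 min blue read 6.8% target and green, with twice the second substrate, read 6.5%. So I put alder beside birch.

The forecast gave 7.5% for alder, 21.5% for maple, 7.2% for birch and 14.5% for oak, with maple best: “Maple's late-fed material is freshest.” Its maple figure stands above my estimate, the direction I expected.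

The flasks gave 7.53% for alder, 21.0% for maple, 7.65% for birch and 14.6% for oak, and maple was best.

    second substrate + partner ⇌ second product (K = 0.510 L mol⁻¹, k = 0.0730 L mol⁻¹ s⁻¹)
    starting material + partner ⇌ target (K = 11.0 L mol⁻¹, k = 0.170 L mol⁻¹ s⁻¹)
    target → over-reaction product (k = 0.0390 s⁻¹)
    2 second substrate → homo dimer (k = 0.210 L mol⁻¹ s⁻¹)

In alder at 0.546 min target fell back at 0.40 of the rate at which it went on, and between 1.25 min and 2.50 min its mean amount over the gain per minute of over-reaction product came to 0.457 min, beside the lifetime of 0.431 min. The same 5.81 lifetimes passed in the alder flask charged with 0.028 M of partner, a quarter of the charge in alder, and it held 20.0% over-reaction product against 62.4%, yet its share was 8.24%.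

(Readings and results stem from a simulated flask from invented constants; noise was put on by code.)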